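**Plan**

- Feature used: ring C (C8, C9, C11–C14) is a 2-hydroxy-3-isopropyl-1,4-quinone fused through C8=C9 to the cycloheptatriene ring B (C5–C10, C20). Its carbons C11–C14 with their oxygen and isopropyl substituents are those of an alkoxy(isopropyl)cyclobutenedione, and C8=C9 is an alkene of ring B.
- Cuts: C8–C14 (restoring the C11–C14 bond of a 4-hydroxycyclobutenone), then C9–C11 (alkenyllithium + cyclobutenedione); in ring B C8=C9 and C10–C20; the enol lactone at C6=C7 (back to a cis anhydride); ring A at C3–C4 and C5–C10.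
- Forward order: ring A with the anhydride, then the C6=C7 enol lactone, then ring B, then the C9 iodide, and ring C last.
- Stereochemistry: C4 and C5 arise together in the Diels–Alder step (cis from the cyclic dienophile, absolute sense from a C2-symmetric pyrrolidine auxiliary); C1 comes from a Corey–Bakshi–Shibata reduction.

Key step: step 17

Numbering: locants C1–C20 are those of the icetexane skeleton of the target (ring A C1–C5, C10; lactone C4–C19(=O)–O–C6).
Auxiliary: the enantiomer of the pyrrolidine is chosen so that (3aS,7aR)-10 is formed in step 4.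

**Route**

Step 1
Reactants: 1 1,1,2,2-tetramethoxyethane; 2 triethyl phosphite
Product: 3 diethyl (1,2,2-trimethoxyethyl)phosphonate
Conditions: BF3·OEt2, CH2Cl2, −20 °C to rt
Reagents that add atoms: none
Why: Michaelis–Arbuzov-type reaction of an acetal, in which BF3 ionises one acetal to an oxocarbenium ion that the phosphite traps before dealkylation, the usual way from acetals to α-alkoxy phosphonates.

Step 2
Reactants: 4 trans-2,5-diphenylpyrrolidine of the appropriate handedness; 5 (E)-4-methoxybut-3-en-2-one
Product: 6 (E)-4-(trans-2,5-diphenylpyrrolidin-1-yl)but-3-en-2-one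
Conditions: MeOH, rt
Reagents that add atoms: none
Why: Addition–elimination (aza-Michael addition, then loss of methanol) of a secondary amine on a β-methoxy enone, the standard access to vinylogous amides.

Step 3
Reactants: 6 (E)-4-(trans-2,5-diphenylpyrrolidin-1-yl)but-3-en-2-one
Product: 7 (E)-1-(trans-2,5-diphenylpyrrolidin-1-yl)-3-(tert-butyldimethylsilyloxy)buta-1,3-diene
Conditions: KN(SiMe3)2, THF, −78 °C; TBSCl
Reagents that add atoms: tert-butyldimethylsilyl chloride, CC(C)(C)[Si](C)(C)Cl
Why: Kinetic deprotonation of the methyl ketone and O-silylation (silyl enol ether formation) should give the 1-amino-3-silyloxydiene.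

Step 4
Reactants: 7 (E)-1-(trans-2,5-diphenylpyrrolidin-1-yl)-3-(tert-butyldimethylsilyloxy)buta-1,3-diene; 8 citraconic anhydride
Product: 10 (3aS,7aR)-3a-methyl-7,7a-dihydro-2-benzofuran-1,3,6(3aH)-trione, via Diels–Alder adduct 9 (not isolated)
Conditions: toluene, −20 °C to rt; then HF·pyridine, MeCN, 0 °C
Reagents that add atoms: none
Why: Diels–Alder reaction in which the CH2 terminus of the electron-rich diene bonds to the unsubstituted dienophile carbon (C10–C5) and the amino terminus to the methyl-bearing carbon (C3–C4), the cyclic dienophile makes C4-methyl and C5–H cis, the C2-symmetric pyrrolidine shields one diene face and so sets the absolute configuration, and HF then cleaves the silyl enol ether and eliminates the auxiliary (E1cB) to the enone.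

Step 5
Reactants: 10 (3aS,7aR)-3a-methyl-7,7a-dihydro-2-benzofuran-1,3,6(3aH)-trione; 3 diethyl (1,2,2-trimethoxyethyl)phosphonate
Product: 12 7-[2-(diethoxyphosphoryl)-1,2-dimethoxyethyl] derivative of enone anhydride 10, via silyl dienol ether 11 (not isolated)
Conditions: TBSOTf, Et3N, CH2Cl2, 0 °C; then 3, Me3SiOTf (0.2 equiv), −78 to −40 °C
Reagents that add atoms: none
Why: Mukaiyama aldol-type addition to an acetal, in which the ketone of 10 can enolise only toward C10, so soft enolisation gives one silyl dienol ether whose C10 attacks the oxocarbenium ion from 3 to form C10–C20; the side-chain centres are erased later.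

Step 6
Reactants: 12 7-[2-(diethoxyphosphoryl)-1,2-dimethoxyethyl] derivative of enone anhydride 10
Product: 13 7-[2-(diethoxyphosphoryl)-1,2-dimethoxyethyl]-3a-methylhexahydro-2-benzofuran-1,3,6-trione
Conditions: H2 (1 atm), Pd/C, EtOAc, rt
Reagents that add atoms: none
Why: Heterogeneous catalytic hydrogenation should saturate the only C=C bond (C2=C3) and leave ketone, anhydride and phosphonate untouched.

Step 7
Reactants: 13 7-[2-(diethoxyphosphoryl)-1,2-dimethoxyethyl]-3a-methylhexahydro-2-benzofuran-1,3,6-trione; 14 (triphenylphosphoranylidene)acetaldehyde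
Product: 15 (E)-2-[4-(2-diethoxyphosphoryl-1,2-dimethoxyethyl)-7a-methyl-1,5-dioxohexahydro-2-benzofuran-3(1H)-ylidene]acetaldehyde
Conditions: CHCl3, 50 °C
Reagents that add atoms: none
Why: Wittig olefination of a cyclic anhydride by a stabilised ylide, which gives an enol lactone at the less hindered carbonyl (C6 on tertiary C5, not C19 on quaternary C4) with the (E) geometry usual for succinic anhydrides, so that C8 lies cis to C5, while the ketone is far less reactive toward this ylide.

Step 8
Reactants: 15 (E)-2-[4-(2-diethoxyphosphoryl-1,2-dimethoxyethyl)-7a-methyl-1,5-dioxohexahydro-2-benzofuran-3(1H)-ylidene]acetaldehyde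
Product: 17 (4S,5R)-9-methoxy-4-methyl-1-oxo ring A/B triene (C6=C7, C8=C9, C10=C20) carrying the C19-to-C6 enol lactone, via enone phosphonate 16 (not isolated)
Conditions: LiCl, DBU, MeCN (0.005 M), 0 °C to rt
Reagents that add atoms: none
Why: Base first expels methanol from the β-methoxy ketone (E1cB) to give the (E)-enone, whose C9 phosphonate carbanion is stabilised through the enone, and an intramolecular vinylogous Horner–Wadsworth–Emmons olefination of the C8 aldehyde (Masamune–Roush conditions) closes the seven-membered ring B and leaves C9 as a methyl enol ether, as α-alkoxy phosphonates do.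

Step 9
Reactants: 17 (4S,5R)-9-methoxy-4-methyl-1-oxo ring A/B triene carrying the C19-to-C6 enol lactone
Product: 18 (1R,4S,5R)-1-hydroxy-9-methoxy ring A/B triene enol lactone
Conditions: (S)-2-methyl-CBS-oxazaborolidine (0.2 equiv), catecholborane, toluene, −78 to −40 °C
Reagents that add atoms: none
Why: Corey–Bakshi–Shibata reduction in which the alkenyl carbon C10 acts as the large group, so the (S)-catalyst should give the (1R)-alcohol, the same face as axial hydride attack anti to the lactone carbonyl on C4; C1 is thus set by matched reagent and substrate control.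

Step 10
Reactants: 18 (1R,4S,5R)-1-hydroxy-9-methoxy ring A/B triene enol lactone
Product: 19 (1R,4S,5R)-1-(tert-butyldimethylsilyloxy)-9-methoxy ring A/B triene enol lactone
Conditions: TBSOTf, 2,6-lutidine, CH2Cl2, −78 °C
Reagents that add atoms: tert-butyldimethylsilyl trifluoromethanesulfonate, CC(C)(C)[Si](C)(C)OS(=O)(=O)C(F)(F)F
Why: Silylation of the secondary allylic alcohol with a silyl triflate and a hindered base protects C1–OH against the organolithium of step 16.

Step 11
Reactants: 19 (1R,4S,5R)-1-(tert-butyldimethylsilyloxy)-9-methoxy ring A/B triene enol lactone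
Product: 20 (1R,4S,5R)-1-(tert-butyldimethylsilyloxy)-9-oxo ring A/B dienone (C6=C7 enol lactone, C8H2, C10=C20)
Conditions: oxalic acid (cat.), THF–H2O, 0 °C
Reagents that add atoms: water, O
Why: Mild acid hydrolysis of the dienol methyl ether by kinetic protonation at C8 (as with steroidal dienol ethers) should give the β,γ-unsaturated C9 ketone, while the less basic enol lactone and the silyl ether persist.

Step 12
Reactants: 20 (1R,4S,5R)-1-(tert-butyldimethylsilyloxy)-9-oxo ring A/B dienone
Product: 21 (1R,4S,5R)-1-(tert-butyldimethylsilyloxy)-9-(trifluoromethanesulfonyloxy) ring A/B triene enol lactone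
Conditions: KN(SiMe3)2, THF, −78 °C; PhNTf2
Reagents that add atoms: N-phenylbis(trifluoromethanesulfonimide), O=S(=O)(N(c1ccccc1)S(=O)(=O)C(F)(F)F)C(F)(F)F
Why: C8–H lies between the C9 ketone and the C6=C7 enol lactone and is the most acidic and most accessible position, so deprotonation and O-sulfonylation (enol triflate formation) should give the C8=C9 dienyl triflate regiospecifically.

Step 13
Reactants: 21 (1R,4S,5R)-1-(tert-butyldimethylsilyloxy)-9-(trifluoromethanesulfonyloxy) ring A/B triene enol lactone
Product: 22 (1R,4S,5R)-1-(tert-butyldimethylsilyloxy)-9-(trimethylstannyl) ring A/B triene enol lactone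
Conditions: Me3SnSnMe3, Pd(PPh3)4 (5 mol%), LiCl, THF, 60 °C
Reagents that add atoms: hexamethylditin, C[Sn](C)(C)[Sn](C)(C)C
Why: Palladium-catalysed stannylation of an alkenyl triflate with a distannane (Stille-type coupling), with chloride assisting the turnover.

Step 14
Reactants: 22 (1R,4S,5R)-1-(tert-butyldimethylsilyloxy)-9-(trimethylstannyl) ring A/B triene enol lactone
Product: 23 (1R,4S,5R)-1-(tert-butyldimethylsilyloxy)-9-iodo ring A/B triene enol lactone
Conditions: I2, CH2Cl2, 0 °C
Reagents that add atoms: iodine, II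
Why: Iododestannylation, an ipso substitution of the alkenylstannane with retention that is much faster than attack of iodine on the triene.

Step 15
Reactants: 24 di-tert-butyl squarate; 25 isopropylmagnesium chloride
Product: 27 3-tert-butoxy-4-isopropylcyclobut-3-ene-1,2-dione, via hydroxycyclobutenone 26 (not isolated)
Conditions: THF, −78 °C; then (CF3CO)2O, −78 to 0 °C; aq. NaHCO3
Reagents that add atoms: none
Why: 1,2-Addition of the Grignard reagent to one squarate carbonyl, then trifluoroacetylation of the carbinol, ionisation assisted by the alkoxy groups and loss of a tert-butyl cation as isobutene, the standard conversion of squarates into 3-alkyl-4-alkoxycyclobutenediones.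

Step 16
Reactants: 23 (1R,4S,5R)-1-(tert-butyldimethylsilyloxy)-9-iodo ring A/B triene enol lactone; 27 3-tert-butoxy-4-isopropylcyclobut-3-ene-1,2-dione
Product: 29 3-tert-butoxy-4-hydroxy-2-isopropylcyclobut-2-enone bearing at C4 the C9 carbon of the 1-O-silylated lactone-fused cycloheptatriene (carbinol epimers), via alkenyllithium 28 (not isolated)
Conditions: t-BuLi (2.1 equiv), THF–Et2O, −100 °C, 5 min; then 27, −100 to −78 °C; aq. NH4Cl
Reagents that add atoms: none
Why: Iodine–lithium exchange at −100 °C should be far faster than attack on the hindered α-quaternary lactone, and the alkenyllithium then adds 1,2 to the ketone-like carbonyl of 27 beside the alkoxy-bearing carbon (the other carbonyl is a vinylogous ester), which places the carbinol carbon C11 next to C12–O-tert-butyl.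

Step 17
Reactants: 29 3-tert-butoxy-4-hydroxy-2-isopropylcyclobut-2-enone bearing at C4 the C9 carbon of the lactone-fused cycloheptatriene
Product: 32 ring C hydroquinone 12-tert-butyl ether of the 1-O-silylated tetracycle, via dienylketene 30 (not isolated), via cyclohexadienone 31 (not isolated)
Conditions: toluene (0.01 M, degassed), 110 °C, 30–60 min
Reagents that add atoms: none
Why: Heating opens the cyclobutenone by conrotatory 4π-electrocyclic cleavage of the C11–C14 bond, the hydroxyl turning outward so that the C9 alkenyl group comes to lie beside the ketene. Ring C then closes by thermal disrotatory 6π-electrocyclisation of the ketene C=C, C12=C11 and C9=C8, which forms C8–C14, and enolisation of the cyclohexadienone (C8–H to the C14 oxygen) gives the hydroquinone. This is the Moore ring expansion of 4-alkenyl-4-hydroxycyclobutenones. No stereocentre is formed, and both carbinol epimers of 29 converge. The substitution pattern is fixed beforehand, isopropyl lying next to the ketene carbon (C13 beside C14) and the tert-butoxy group next to the carbinol carbon (C12 beside C11). The cascade must outrun 1,5-hydrogen shifts of the cycloheptatriene (C5–H) and loss of isobutene, which the easy opening of alkenyl-substituted hydroxycyclobutenones near 100 °C, high dilution and a short heating time should secure, and no oxidant touches the enol lactone, the triene or the allylic silyl ether.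

Step 18
Reactants: 32 ring C hydroquinone 12-tert-butyl ether of the 1-O-silylated tetracycle
Product: 33 1-O-(tert-butyldimethylsilyl)-12-O-tert-butyl derivative of the target
Conditions: Ag2O, MgSO4, Et2O, rt
Reagents that add atoms: none
Why: Two-electron oxidation of the para-hydroquinone to the quinone under neutral conditions that should spare enol lactone, triene and silyl ether.

Step 19
Reactants: 33 1-O-(tert-butyldimethylsilyl)-12-O-tert-butyl derivative of the target
Product: 34 1-O-(tert-butyldimethylsilyl) derivative of the target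
Conditions: CF3CO2H, CH2Cl2, 0 °C
Reagents that add atoms: none
Why: Acidolysis of the tert-butyl vinylogous ester (ionisation, loss of isobutene) frees the C12 hydroxyl without any nucleophile or base that could open the enol lactone.

Step 20
Reactants: 34 1-O-(tert-butyldimethylsilyl) derivative of the target
Product: 35 target
Conditions: HF·pyridine, THF, 0 °C to rt
Reagents that add atoms: none
Why: Desilylation of the secondary silyl ether with buffered HF should release the C1 alcohol without ionising the allylic C1–O bond.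

**Compound list**

1 | 1,1,2,2-tetramethoxyethane | COC(OC)C(OC)OC | starting material
2 | triethyl phosphite | CCOP(OCC)OCC | starting material
3 | diethyl (1,2,2-trimethoxyethyl)phosphonate (racemic) | CCOP(=O)(OCC)C(OC)C(OC)OC | intermediate
4 | trans-2,5-diphenylpyrrolidine (one enantiomer; pyrrolidine stereochemistry not shown here or in 6, 7 and 9) | c1ccccc1C1CCC(c2ccccc2)N1 | starting material
5 | (E)-4-methoxybut-3-en-2-one | CO/C=C/C(C)=O | starting material
6 | (E)-4-(trans-2,5-diphenylpyrrolidin-1-yl)but-3-en-2-one | CC(=O)/C=C/N1C(CCC1c1ccccc1)c1ccccc1 | intermediate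
7 | (E)-1-(trans-2,5-diphenylpyrrolidin-1-yl)-3-(tert-butyldimethylsilyloxy)buta-1,3-diene | C=C(O[Si](C)(C)C(C)(C)C)/C=C/N1C(CCC1c1ccccc1)c1ccccc1 | intermediate
8 | citraconic anhydride (3-methylfuran-2,5-dione) | CC1=CC(=O)OC1=O | starting material
9 | Diels–Alder adduct: 6-(tert-butyldimethylsilyloxy)-3a-methyl-4-(trans-2,5-diphenylpyrrolidin-1-yl)-3a,4,7,7a-tetrahydro-2-benzofuran-1,3-dione, amine cis to the anhydride, ring fusion as in 10 | CC(C)(C)[Si](C)(C)OC1=C[C@H](N2C(CCC2c2ccccc2)c2ccccc2)[C@]3(C)C(=O)OC(=O)[C@@H]3C1 | intermediate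
10 | (3aS,7aR)-3a-methyl-7,7a-dihydro-2-benzofuran-1,3,6(3aH)-trione (cis-fused enone anhydride; C4 methyl, C5–H) | O=C1C=C[C@]2(C)C(=O)OC(=O)[C@@H]2C1 | intermediate
11 | 6-(tert-butyldimethylsilyloxy)-3a-methyl-3a,7a-dihydro-2-benzofuran-1,3-dione (silyl dienol ether of 10, C1=C10 and C2=C3) | CC(C)(C)[Si](C)(C)OC1=C[C@H]2C(=O)OC(=O)[C@@]2(C)C=C1 | intermediate
12 | 7-[2-(diethoxyphosphoryl)-1,2-dimethoxyethyl] derivative of 10 (side chain on C10; side-chain centres undefined) | O=C1C=C[C@]2(C)C(=O)OC(=O)[C@@H]2C1C(OC)C(OC)P(=O)(OCC)OCC | intermediate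
13 | 7-[2-(diethoxyphosphoryl)-1,2-dimethoxyethyl]-3a-methylhexahydro-2-benzofuran-1,3,6-trione ((4S,5R) ring fusion) | O=C1CC[C@]2(C)C(=O)OC(=O)[C@@H]2C1C(OC)C(OC)P(=O)(OCC)OCC | intermediate
14 | (triphenylphosphoranylidene)acetaldehyde | O=CC=P(c1ccccc1)(c1ccccc1)c1ccccc1 | starting material
15 | (E)-2-[4-(2-diethoxyphosphoryl-1,2-dimethoxyethyl)-7a-methyl-1,5-dioxohexahydro-2-benzofuran-3(1H)-ylidene]acetaldehyde (enol lactone, C19 carbonyl on C4, formyl cis to C5) | O=C1CC[C@]2(C)C(=O)O/C(=C/C=O)[C@@H]2C1C(OC)C(OC)P(=O)(OCC)OCC | intermediate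
16 | enone phosphonate: 15 after loss of methanol, (E)-C10=C20 with C20H–C9H(OMe)–P(O)(OEt)2 | O=C1CC[C@]2(C)C(=O)O/C(=C/C=O)[C@@H]2/C1=C\C(OC)P(=O)(OCC)OCC | intermediate
17 | (4S,5R)-9-methoxy-4-methyl-1-oxo ring A/B triene (C6=C7, C8=C9, C10=C20) with the C19-to-C6 enol lactone | O=C1CC[C@]2(C)C(=O)OC3=CC=C(OC)C=C1[C@H]23 | intermediate
18 | (1R,4S,5R)-1-hydroxy-9-methoxy ring A/B triene enol lactone | O[C@@H]1CC[C@]2(C)C(=O)OC3=CC=C(OC)C=C1[C@H]23 | intermediate
19 | (1R,4S,5R)-1-(tert-butyldimethylsilyloxy)-9-methoxy ring A/B triene enol lactone | CC(C)(C)[Si](C)(C)O[C@@H]1CC[C@]2(C)C(=O)OC3=CC=C(OC)C=C1[C@H]23 | intermediate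
20 | (1R,4S,5R)-1-(tert-butyldimethylsilyloxy)-9-oxo ring A/B dienone (C6=C7 enol lactone, C8H2, C10=C20) | CC(C)(C)[Si](C)(C)O[C@@H]1CC[C@]2(C)C(=O)OC3=CCC(=O)C=C1[C@H]23 | intermediate
21 | (1R,4S,5R)-1-(tert-butyldimethylsilyloxy)-9-(trifluoromethanesulfonyloxy) ring A/B triene enol lactone | CC(C)(C)[Si](C)(C)O[C@@H]1CC[C@]2(C)C(=O)OC3=CC=C(OS(=O)(=O)C(F)(F)F)C=C1[C@H]23 | intermediate
22 | (1R,4S,5R)-1-(tert-butyldimethylsilyloxy)-9-(trimethylstannyl) ring A/B triene enol lactone | CC(C)(C)[Si](C)(C)O[C@@H]1CC[C@]2(C)C(=O)OC3=CC=C([Sn](C)(C)C)C=C1[C@H]23 | intermediate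
23 | (1R,4S,5R)-1-(tert-butyldimethylsilyloxy)-9-iodo ring A/B triene enol lactone | CC(C)(C)[Si](C)(C)O[C@@H]1CC[C@]2(C)C(=O)OC3=CC=C(I)C=C1[C@H]23 | intermediate
24 | di-tert-butyl squarate (3,4-di-tert-butoxycyclobut-3-ene-1,2-dione) | CC(C)(C)OC1=C(OC(C)(C)C)C(=O)C1=O | starting material
25 | isopropylmagnesium chloride | CC(C)[Mg]Cl | starting material
26 | 2,3-di-tert-butoxy-4-hydroxy-4-isopropylcyclobut-2-enone | CC(C)C1(O)C(OC(C)(C)C)=C(OC(C)(C)C)C1=O | intermediate
27 | 3-tert-butoxy-4-isopropylcyclobut-3-ene-1,2-dione | CC(C)C1=C(OC(C)(C)C)C(=O)C1=O | intermediate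
28 | C9 alkenyllithium of the 1-O-silylated lactone-fused cycloheptatriene | [Li]C2=CC=C3OC(=O)[C@@]4(C)CC[C@@H](O[Si](C)(C)C(C)(C)C)C(=C2)[C@@H]34 | intermediate
29 | 3-tert-butoxy-4-hydroxy-2-isopropylcyclobut-2-enone with C4 bonded to C9 of the 1-O-silylated lactone-fused cycloheptatriene (carbinol epimers) | CC(C)C1=C(OC(C)(C)C)C(O)(C1=O)C2=CC=C3OC(=O)[C@@]4(C)CC[C@@H](O[Si](C)(C)C(C)(C)C)C(=C2)[C@@H]34 | intermediate
30 | dienylketene: O=C14=C13(iPr)–C12(O-tert-butyl)=C11(OH)–C9 of the cycloheptatriene, C9 cis to C13 | CC(C)C(=C=O)/C(OC(C)(C)C)=C(/O)C2=CC=C3OC(=O)[C@@]4(C)CC[C@@H](O[Si](C)(C)C(C)(C)C)C(=C2)[C@@H]34 | intermediate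
31 | cyclohexadienone: C14 ketone, C13=C12, C11(OH)=C9, sp3 C8–H (keto tautomer of 32) | CC(C)C1=C(OC(C)(C)C)C(O)=C2C(C=C3OC(=O)[C@@]4(C)CC[C@@H](O[Si](C)(C)C(C)(C)C)C(=C2)[C@@H]34)C1=O | intermediate
32 | ring C hydroquinone (11,14-diol) 12-tert-butyl ether, 1-O-tert-butyldimethylsilyl, (1R,4S,5R) | CC(C)c1c(OC(C)(C)C)c(O)c2c(C=C3OC(=O)[C@@]4(C)CC[C@@H](O[Si](C)(C)C(C)(C)C)C(=C2)[C@@H]34)c1O | intermediate
33 | 1-O-(tert-butyldimethylsilyl)-12-O-tert-butyl derivative of the target | CC(C)C1=C(OC(C)(C)C)C(=O)C2=C(C=C3OC(=O)[C@@]4(C)CC[C@@H](O[Si](C)(C)C(C)(C)C)C(=C2)[C@@H]34)C1=O | intermediate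
34 | 1-O-(tert-butyldimethylsilyl) derivative of the target | CC(C)C1=C(O)C(=O)C2=C(C=C3OC(=O)[C@@]4(C)CC[C@@H](O[Si](C)(C)C(C)(C)C)C(=C2)[C@@H]34)C1=O | intermediate
35 | target, (1R,4S,5R) | CC(C)C1=C(O)C(=O)C2=C(C=C3OC(=O)[C@@]4(C)CC[C@@H](O)C(=C2)[C@@H]34)C1=O | target

**Step count and risks**

Total steps: 20. Longest linear sequence: 18 (steps 2–14 and 16–20).

Step 5. The acetal carbon of 3 carries a methoxy and a phosphoryl neighbour, so ionisation to the oxocarbenium ion may be too slow, and the phosphoryl oxygen may tie up the silyl Lewis acid, so that the silyl dienol ether simply reverts to 10. The fallback sets out from 10 and builds ring B without the phosphonate. The silyl dienol ether 11 is treated with commercial 1,1,2-trimethoxyethane and Me3SiOTf to give the 7-(1,2-dimethoxyethyl) enone anhydride F1, which is hydrogenated over Pd/C to the saturated ketone anhydride F2 and olefinated with ylide 14 to the enol lactone aldehyde F3. Acid (p-TsOH, benzene, 60 °C) then removes methanol to give the (E)-2-methoxyethylidene ketone F4, whose dienol attacks the C8 aldehyde through C9 and dehydrates (vinylogous aldol condensation). The route is rejoined at 17.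

Step 7. The formyl ylide is a weak nucleophile, so olefination of the anhydride may be slow enough for attack at the ring ketone or a second olefination of the product aldehyde to compete. The fallback sets out from 13 and uses the more nucleophilic S-ethyl (triphenylphosphoranylidene)ethanethioate to form the thioester enol lactone F5, which a Fukuyama reduction (Et3SiH, Pd/C, acetone) converts into the aldehyde. The route is rejoined at 15.

Step 16. Attack of t-BuLi or of the alkenyllithium on the enol lactone, or proton transfer, may compete with exchange and carbonyl addition. The fallback sets out from 23 and avoids organolithium reagents: insertion of zinc (Zn dust, LiCl, THF, 25–40 °C) gives the alkenylzinc iodide F6, which does not attack esters, and its addition to dione 27 is promoted by MgCl2. The route is rejoined at 29.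

Further compounds
F1 | step 5 | 7-(1,2-dimethoxyethyl) derivative of enone anhydride 10 | O=C1C=C[C@]2(C)C(=O)OC(=O)[C@@H]2C1C(OC)COC
F2 | step 5 | 7-(1,2-dimethoxyethyl)-3a-methylhexahydro-2-benzofuran-1,3,6-trione | O=C1CC[C@]2(C)C(=O)OC(=O)[C@@H]2C1C(OC)COC
F3 | step 5 | (E)-2-[4-(1,2-dimethoxyethyl)-7a-methyl-1,5-dioxohexahydro-2-benzofuran-3(1H)-ylidene]acetaldehyde | O=C1CC[C@]2(C)C(=O)O/C(=C/C=O)[C@@H]2C1C(OC)COC
F4 | step 5 | (E)-2-[4-((E)-2-methoxyethylidene)-7a-methyl-1,5-dioxohexahydro-2-benzofuran-3(1H)-ylidene]acetaldehyde | O=C1CC[C@]2(C)C(=O)O/C(=C/C=O)[C@@H]2/C1=C\COC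
F5 | step 7 | S-ethyl (E)-2-[4-(2-diethoxyphosphoryl-1,2-dimethoxyethyl)-7a-methyl-1,5-dioxohexahydro-2-benzofuran-3(1H)-ylidene]ethanethioate | O=C1CC[C@]2(C)C(=O)O/C(=C/C(=O)SCC)[C@@H]2C1C(OC)C(OC)P(=O)(OCC)OCC
F6 | step 16 | C9 alkenylzinc iodide of the 1-O-silylated lactone-fused cycloheptatriene | I[Zn]C2=CC=C3OC(=O)[C@@]4(C)CC[C@@H](O[Si](C)(C)C(C)(C)C)C(=C2)[C@@H]34
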